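## Retrosynthetic overview

1. Target ⇒ angeloylation of the C8 alcohol ⇒ C7–C8 bond by a cathodic Ni/Cr coupling of a ring alkenyl triflate with an (S)-β,γ-epoxy aldehyde; the C10 oxirane oxygen steers C8 (1,3-anti).
2. Alkenyl triflate ⇒ methyl ketone ⇒ ozonolysis of the isopropenyl group of a fully oxygenated (R)-carvone derivative.
3. All-cis ring array from (R)-carvone: α′-hydroxylation (trans), Mitsunobu inversion with angelic acid, Luche reduction, hydroxyl-directed epoxidation, acetylation.
4. Epoxy aldehyde ⇒ (S)-α-hydroxy-γ-butyrolactone (L-malic acid series): chloride with inversion, double MeMgCl addition with oxirane closure (second inversion), oxidation.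
5. Ring order: the carbocycle is bought with carvone; the ring oxirane is closed in step 4; the side-chain oxirane is closed in step 9, before the fragments are joined.

Assumption: ring locants are those of the cyclohexyl ester names (C1 carries the ring angelate, C2 the acetate, C3 the methyl, C6 the side chain), which are also the bisabolane locants; the side chain is C7–C11 and C14 is the exocyclic methylene.

## Route

Step 1
Reactants: 1 (R)-(−)-carvone
Product: 4 (5S,6S)-6-hydroxy-2-methyl-5-(prop-1-en-2-yl)cyclohex-2-en-1-one (trans-α′-hydroxycarvone), via silyl dienol ether 2 (not isolated), via α′-silyloxy ketone 3 (not isolated)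
Conditions: LiN(i-Pr)2, THF, −78 °C, then Me3SiCl; mCPBA, CH2Cl2, 0 °C; 1 M HCl, THF, rt
Reagents that add atoms: 3-chloroperoxybenzoic acid (mCPBA), OOC(=O)c1cccc(Cl)c1; chlorotrimethylsilane, C[Si](C)(C)Cl (carried in 2 and 3 only)
Why: Rubottom oxidation: the kinetic cross-conjugated enolate is trapped on oxygen and mCPBA attacks the silyl enol ether on the face away from the neighbouring isopropenyl group, so the new hydroxyl is trans to it.

Step 2
Reactants: 4 trans-α′-hydroxycarvone; 5 angelic acid, (Z)-2-methylbut-2-enoic acid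
Product: 6 (1R,6S)-3-methyl-2-oxo-6-(prop-1-en-2-yl)cyclohex-3-en-1-yl (Z)-2-methylbut-2-enoate (cis-α′-angeloyloxycarvone)
Conditions: PPh3, DIAD, THF, 0 °C → rt
Reagents that add atoms: none
Why: Mitsunobu esterification: the carboxylate displaces the oxyphosphonium group in an SN2 step made easy by the adjacent carbonyl, which inverts the carbinol carbon and puts the angelate cis to the isopropenyl group.

Step 3
Reactants: 6 cis-α′-angeloyloxycarvone
Product: 7 (1R,2S,6S)-2-hydroxy-3-methyl-6-(prop-1-en-2-yl)cyclohex-3-en-1-yl (Z)-2-methylbut-2-enoate (all-cis)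
Conditions: NaBH4, CeCl3·7H2O, MeOH, −78 °C
Reagents that add atoms: none
Why: Luche 1,2-reduction: hydride attacks the carbonyl face anti to the axial α-angeloyloxy group (Felkin–Anh) and to the isopropenyl group, so the new hydroxyl is cis to both and the enoate is untouched.

Step 4
Reactants: 7 all-cis allylic alcohol
Product: 8 (1R,2R,3R,4S,6S)-3,4-epoxy-2-hydroxy-3-methyl-6-(prop-1-en-2-yl)cyclohexyl (Z)-2-methylbut-2-enoate
Conditions: VO(acac)2 (2 mol %), t-BuOOH, CH2Cl2, 0 °C → rt
Reagents that add atoms: tert-butyl hydroperoxide, CC(C)(C)OO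
Why: Hydroxyl-directed vanadium-catalysed epoxidation: the allylic vanadate ester delivers oxygen syn to the C2 hydroxyl, which sets C3 and C4, while the isopropenyl and angelate alkenes have no directing group and stay.

Step 5
Reactants: 8 epoxy alcohol
Product: 9 (1R,2R,3S,4S,6S)-2-acetoxy-3,4-epoxy-3-methyl-6-(prop-1-en-2-yl)cyclohexyl (Z)-2-methylbut-2-enoate
Conditions: Ac2O, pyridine, DMAP (cat.), CH2Cl2, 0 °C → rt
Reagents that add atoms: acetic anhydride, CC(=O)OC(C)=O
Why: DMAP-catalysed O-acetylation (nucleophilic acyl transfer) of the only free hydroxyl; no stereocenter is touched and capping it stops any 1,2-acyl shift.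

Step 6
Reactants: 9 epoxy acetate
Product: 11 (1R,2R,3S,4S,6R)-2-acetoxy-6-acetyl-3,4-epoxy-3-methylcyclohexyl (Z)-2-methylbut-2-enoate, via secondary ozonide 10 (not isolated)
Conditions: O3, CH2Cl2, −78 °C (Sudan Red 7B end point); PPh3, −78 °C → rt
Reagents that add atoms: ozone, [O-][O+]=O
Why: Ozonolysis (Criegee mechanism) with reductive work-up: the electron-rich 1,1-disubstituted alkene is cleaved much faster than the conjugated angelate alkene, and the neutral work-up leaves C6, now α to a ketone, unepimerised.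

Step 7
Reactants: 11 methyl ketone
Product: 13 (1R,2R,3S,4S,6R)-2-acetoxy-3,4-epoxy-3-methyl-6-{1-[(trifluoromethanesulfonyl)oxy]ethenyl}cyclohexyl (Z)-2-methylbut-2-enoate, via potassium enolate 12 (not isolated)
Conditions: KN(SiMe3)2, THF, −78 °C; PhNTf2, −78 → −20 °C
Reagents that add atoms: N-phenylbis(trifluoromethanesulfonimide), O=S(=O)(N(c1ccccc1)S(=O)(=O)C(F)(F)F)C(F)(F)F
Why: Kinetic enolate O-triflation: the bulky amide removes a methyl proton at −78 °C, so the terminal enolate is trapped before it can equilibrate, and C6 and the β-angelate are left alone.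

Step 8
Reactants: 14 (S)-α-hydroxy-γ-butyrolactone, (3S)-3-hydroxyoxolan-2-one
Product: 15 (3R)-3-chlorooxolan-2-one
Conditions: PPh3, N-chlorosuccinimide, THF, 0 °C → rt
Reagents that add atoms: N-chlorosuccinimide, O=C1CCC(=O)N1Cl
Why: Appel-type chlorination: chloride displaces the oxyphosphonium group by SN2, inverting the carbinol carbon from S to R.

Step 9
Reactants: 15 (3R)-3-chlorooxolan-2-one
Product: 17 2-[(2S)-3,3-dimethyloxiran-2-yl]ethan-1-ol, via chlorohydrin 16 (not isolated)
Conditions: MeMgCl (2.3 equiv), THF, −78 → 0 °C; aq. NaOH, rt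
Reagents that add atoms: methylmagnesium chloride, C[Mg]Cl
Why: Double Grignard addition to the lactone carbonyl, then Williamson-type 3-exo-tet closure in which the tertiary alkoxide displaces chloride with inversion, so two inversions from 14 give the (S)-oxirane that becomes C10.

Step 10
Reactants: 17 epoxy alcohol
Product: 18 2-[(2S)-3,3-dimethyloxiran-2-yl]acetaldehyde
Conditions: Dess–Martin periodinane, pyridine, CH2Cl2, 0 °C; used at once
Reagents that add atoms: none
Why: Dess–Martin oxidation under buffered non-basic conditions gives the labile β,γ-epoxy aldehyde without β-elimination or loss of the C10 configuration.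

Step 11
Reactants: 13 alkenyl triflate; 18 (S)-epoxy aldehyde
Product: 19 (1R,2R,3S,4S,6S,8S,10S)-2-acetoxy-3,4:10,11-diepoxy-8-hydroxybisabol-7(14)-en-1-yl (Z)-2-methylbut-2-enoate
Conditions: CrCl2 (15 mol %), NiCl2·DME (3 mol %), 2,9-dimethyl-1,10-phenanthroline (3 mol %), Cp2ZrCl2 (1.1 equiv), LiCl, Bu4NPF6, MeCN–THF, divided cell, Zn anode, Ni-foam cathode, constant current, 0 °C
Reagents that add atoms: none
Why: Proposed new method: an oxirane-directed electroreductive Nozaki–Hiyama–Kishi alkenylation in which zerovalent nickel inserts into the C–OTf bond of 13, the alkenyl group passes to chromium that the cathode keeps divalent, and the resulting trivalent alkenylchromium binds the aldehyde oxygen and the oxirane oxygen of 18 in a six-membered chelate (MeCN–THF instead of DMF leaves both sites free) and delivers the alkenyl group to the carbonyl face remote from the gem-dimethyl oxirane carbon, which forms C7–C8 and sets C8 1,3-anti (8S) to C10, while Cp2ZrCl2 frees the chromium alkoxide and the divided cell keeps anodic zinc salts away from both oxiranes; the closest known reactions are the Ni/Cr-catalysed electrochemical Nozaki–Hiyama–Kishi coupling of alkenyl (pseudo)halides with aldehydes and chelation-controlled (Cram–Reetz) 1,3-anti additions to β-alkoxy aldehydes.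

Step 12
Reactants: 19 C8 alcohol; 5 angelic acid
Product: 21 (1R,2R,3S,4S,6S,8S,10S)-2-acetoxy-3,4:10,11-diepoxybisabol-7(14)-ene-1,8-diyl bis[(Z)-2-methylbut-2-enoate] (CNP0316628.1), via mixed anhydride 20 (not isolated)
Conditions: 5, 2,4,6-Cl3C6H2COCl, Et3N, toluene, rt; then 19, 80 °C
Reagents that add atoms: 2,4,6-trichlorobenzoyl chloride, O=C(Cl)c1c(Cl)cc(Cl)cc1Cl (carried in 20 only)
Why: Yamaguchi mixed-anhydride esterification, which gives angelates without Z→E isomerisation; only the O–H bond of the C8 alcohol reacts, so its configuration is kept.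

## Compound list

1 | (R)-(−)-carvone, (5R)-2-methyl-5-(prop-1-en-2-yl)cyclohex-2-en-1-one | C=C(C)[C@@H]1CC=C(C)C(=O)C1 | starting material
2 | trimethyl{[(3R)-6-methyl-3-(prop-1-en-2-yl)cyclohexa-1,5-dien-1-yl]oxy}silane (silyl dienol ether of 1) | C=C(C)[C@@H]1CC=C(C)C(O[Si](C)(C)C)=C1 | intermediate (not isolated)
3 | (5S,6S)-2-methyl-5-(prop-1-en-2-yl)-6-[(trimethylsilyl)oxy]cyclohex-2-en-1-one | C=C(C)[C@@H]1CC=C(C)C(=O)[C@H]1O[Si](C)(C)C | intermediate (not isolated)
4 | (5S,6S)-6-hydroxy-2-methyl-5-(prop-1-en-2-yl)cyclohex-2-en-1-one (hydroxyl trans to isopropenyl) | C=C(C)[C@@H]1CC=C(C)C(=O)[C@H]1O | intermediate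
5 | angelic acid, (Z)-2-methylbut-2-enoic acid | C/C=C(/C)C(=O)O | starting material
6 | (1R,6S)-3-methyl-2-oxo-6-(prop-1-en-2-yl)cyclohex-3-en-1-yl (Z)-2-methylbut-2-enoate (angelate cis to isopropenyl) | C=C(C)[C@@H]1CC=C(C)C(=O)[C@@H]1OC(=O)/C(C)=C\C | intermediate
7 | (1R,2S,6S)-2-hydroxy-3-methyl-6-(prop-1-en-2-yl)cyclohex-3-en-1-yl (Z)-2-methylbut-2-enoate (all-cis) | C=C(C)[C@@H]1CC=C(C)[C@H](O)[C@@H]1OC(=O)/C(C)=C\C | intermediate
8 | (1R,2R,3R,4S,6S)-3,4-epoxy-2-hydroxy-3-methyl-6-(prop-1-en-2-yl)cyclohexyl (Z)-2-methylbut-2-enoate (all oxygens and isopropenyl on one face) | C=C(C)[C@@H]1C[C@@H]2O[C@]2(C)[C@H](O)[C@@H]1OC(=O)/C(C)=C\C | intermediate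
9 | (1R,2R,3S,4S,6S)-2-acetoxy-3,4-epoxy-3-methyl-6-(prop-1-en-2-yl)cyclohexyl (Z)-2-methylbut-2-enoate | C=C(C)[C@@H]1C[C@@H]2O[C@]2(C)[C@H](OC(C)=O)[C@@H]1OC(=O)/C(C)=C\C | intermediate
10 | secondary ozonide of 9 (3-methyl-1,2,4-trioxolan-3-yl group at C6; epimers at the acetal carbon) | CC1(OCOO1)[C@@H]1C[C@@H]2O[C@]2(C)[C@H](OC(C)=O)[C@@H]1OC(=O)/C(C)=C\C | intermediate (not isolated)
11 | (1R,2R,3S,4S,6R)-2-acetoxy-6-acetyl-3,4-epoxy-3-methylcyclohexyl (Z)-2-methylbut-2-enoate | CC(=O)[C@@H]1C[C@@H]2O[C@]2(C)[C@H](OC(C)=O)[C@@H]1OC(=O)/C(C)=C\C | intermediate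
12 | potassium enolate of 11, terminal CH2=C(OK)– at C6 | [K+].C=C([O-])[C@@H]1C[C@@H]2O[C@]2(C)[C@H](OC(C)=O)[C@@H]1OC(=O)/C(C)=C\C | intermediate (not isolated)
13 | (1R,2R,3S,4S,6R)-2-acetoxy-3,4-epoxy-3-methyl-6-{1-[(trifluoromethanesulfonyl)oxy]ethenyl}cyclohexyl (Z)-2-methylbut-2-enoate | C=C(OS(=O)(=O)C(F)(F)F)[C@@H]1C[C@@H]2O[C@]2(C)[C@H](OC(C)=O)[C@@H]1OC(=O)/C(C)=C\C | intermediate
14 | (S)-α-hydroxy-γ-butyrolactone, (3S)-3-hydroxyoxolan-2-one | O[C@H]1CCOC1=O | starting material
15 | (3R)-3-chlorooxolan-2-one | Cl[C@@H]1CCOC1=O | intermediate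
16 | (3R)-3-chloro-4-methylpentane-1,4-diol | OCC[C@@H](Cl)C(C)(C)O | intermediate (not isolated)
17 | 2-[(2S)-3,3-dimethyloxiran-2-yl]ethan-1-ol | OCC[C@@H]1OC1(C)C | intermediate
18 | 2-[(2S)-3,3-dimethyloxiran-2-yl]acetaldehyde | O=CC[C@@H]1OC1(C)C | intermediate
19 | (1R,2R,3S,4S,6S,8S,10S)-2-acetoxy-3,4:10,11-diepoxy-8-hydroxybisabol-7(14)-en-1-yl (Z)-2-methylbut-2-enoate | C=C([C@H](C[C@@H]1OC1(C)C)O)[C@@H]1C[C@@H]2O[C@]2(C)[C@H](OC(C)=O)[C@@H]1OC(=O)/C(C)=C\C | intermediate
20 | (Z)-2-methylbut-2-enoic 2,4,6-trichlorobenzoic anhydride | C/C=C(/C)C(=O)OC(=O)c1c(Cl)cc(Cl)cc1Cl | intermediate (not isolated)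
21 | (1R,2R,3S,4S,6S,8S,10S)-2-acetoxy-3,4:10,11-diepoxybisabol-7(14)-ene-1,8-diyl bis[(Z)-2-methylbut-2-enoate], CNP0316628.1 | C=C([C@H](C[C@@H]1OC1(C)C)OC(=O)/C(C)=C\C)[C@@H]1C[C@@H]2O[C@]2(C)[C@H](OC(C)=O)[C@@H]1OC(=O)/C(C)=C\C | target

## Step count and risks

Total steps: 12 (steps 1–7 on the ring branch, steps 8–10 on the side-chain branch, steps 11 and 12 after the union).
Longest linear sequence: 9 steps (1, 2, 3, 4, 5, 6, 7, 11, 12, starting from 1).

The three steps most likely to fail:

Step 2 (Mitsunobu on a hindered α-hydroxy ketone; the risks are poor conversion and Z→E isomerisation of the angelate). The fallback sets out from 4. Compound 4 is sulfonylated (4-O2NC6H4SO2Cl, pyridine, CH2Cl2, 0 °C) to the α-keto 4-nitrobenzenesulfonate F1. F1 is then displaced by cesium (Z)-2-methylbut-2-enoate (made from 5 and Cs2CO3; DMF, 0 °C). This carboxylate SN2 reaction on an isolated α-keto sulfonate inverts the carbinol carbon without phosphine or azo reagents. The fallback comes back to the route at 6.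

Step 7 (kinetic O-triflation beside a β-acyloxy group; the risks are E1cB loss of the angelate, epimerisation at C6 and enolisation of the acetate). The fallback sets out from 11 and avoids enolate chemistry. Compound 11 is condensed with hydrazine hydrate (EtOH, 0 °C → rt) to the hydrazone F2. F2 is oxidised with I2 and 1,1,3,3-tetramethylguanidine (THF, 0 °C; Barton vinyl iodide synthesis) to the alkenyl iodide F3. F3 takes the place of 13 in step 11, and the fallback comes back to the route at 19.

Step 11 (the proposed new reaction; the risks are Lewis-acid opening of either oxirane and weak 1,3-induction). The fallback sets out from 13 and 18 and uses known chemistry: the classical stoichiometric Nozaki–Hiyama–Kishi coupling (CrCl2 4 equiv, NiCl2 1 mol %, DMSO–THF, rt). This tolerates esters and epoxides but gives C8 as a mixture. Compound 19 is separated by chromatography from its C8 epimer F4 and goes on to step 12. F4 is converged on the target by a Mitsunobu esterification with 5 (PPh3, DIAD, toluene, 0 °C), which inverts C8. The fallback comes back to the route at 19 and, for the epimer, at 21.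

## Further compounds

F1 | step 2 | (1S,6S)-3-methyl-2-oxo-6-(prop-1-en-2-yl)cyclohex-3-en-1-yl 4-nitrobenzenesulfonate | C=C(C)[C@@H]1CC=C(C)C(=O)[C@H]1OS(=O)(=O)c1ccc(cc1)[N+](=O)[O-]
F2 | step 7 | hydrazone of 11 (C=N–NH2 in place of the acetyl C=O) | CC(=NN)[C@@H]1C[C@@H]2O[C@]2(C)[C@H](OC(C)=O)[C@@H]1OC(=O)/C(C)=C\C
F3 | step 7 | alkenyl iodide, 6-(1-iodoethenyl) analogue of 13 | C=C(I)[C@@H]1C[C@@H]2O[C@]2(C)[C@H](OC(C)=O)[C@@H]1OC(=O)/C(C)=C\C
F4 | step 11 | (8R) epimer of 19 | C=C([C@@H](C[C@@H]1OC1(C)C)O)[C@@H]1C[C@@H]2O[C@]2(C)[C@H](OC(C)=O)[C@@H]1OC(=O)/C(C)=C\C
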